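**Retrosynthetic overview**

- The target is reached by fluoride cleavage of its bis(triisopropylsilyl) ether; rings A and C both come from vanillin, and ring B is the only ring formed, last.
- Ring B is closed through the C8a–C1 bond by a stereoconvergent, silicon-directed ipso-Friedel–Crafts reaction of an open-chain (E)-2-substituted cinnamaldehyde with a benzylic acetate at C1 and SiMe3 on C8a; both C1 epimers should converge on the 1,2-trans product, with Me3SiOAc as the only by-product.
- Enabling feature: the oxygen on C4' of ring C, para to C1, makes C1 an easily ionised, planar (quinone-methide-like) cation; and C8a lies between the C8 methoxy group and the C4a side chain, the one site where directed lithiation can place the ipso-directing silicon.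
- The cyclisation precursor comes from an aldol condensation (C3=C4) of a 2-silylated vanillin ether (ring A) with a chiral aldehyde carrying C1, C2, C3 and both oxygenated carbons.
- C2 is set by an iridium-catalysed (hydroxymethyl)allylation of silyl-protected vanillin (ring C).

Key step: step 8

Remark on the chemistry: only C2 must be fixed before the key step; the C1 configuration drawn for the open-chain intermediates (the expected major anti isomer) is immaterial because C1 becomes planar in step 8, and the SEGPHOS antipode is taken to be the one that gives the 2R series.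

**Step 1**
Reactants: 1 vanillin (4-hydroxy-3-methoxybenzaldehyde)
Product: 2 3-methoxy-4-[(triisopropylsilyl)oxy]benzaldehyde
Conditions: i-Pr3SiCl, imidazole, DMF, rt
Reagents that add atoms: triisopropylsilyl chloride, CC(C)[Si](Cl)(C(C)C)C(C)C
Why: Standard phenol silylation; the bulky silyl ether should survive organolithium, mild base, Lewis acid and oxidants, and is removable by fluoride at the end without touching the alkyl acetate.

**Step 2**
Reactants: 2 3-methoxy-4-[(triisopropylsilyl)oxy]benzaldehyde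
Product: 6 3-methoxy-4-[(triisopropylsilyl)oxy]-2-(trimethylsilyl)benzaldehyde, via lithium alpha-amino alkoxide 3 (not isolated), via 2-lithio alpha-amino alkoxide 4 (not isolated), via 2-silyl alpha-amino alkoxide 5 (not isolated)
Conditions: LiN(Me)CH2CH2NMe2 (from Me2NCH2CH2NHMe and n-BuLi), THF, −20 °C; n-BuLi, −20 °C; Me3SiCl, −78 °C → rt; H2O
Reagents that add atoms: chlorotrimethylsilane, C[Si](C)(C)Cl; lithium N,N,N'-trimethylethylenediamide, [Li]N(C)CCN(C)C (atoms kept only in 3 to 5); n-butyllithium, [Li]CCCC (lithium kept only in 4)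
Why: Directed ortho-metalation through an in situ alpha-amino alkoxide, which protects the aldehyde and should direct lithiation to C2, the site activated cooperatively by the chelating amino alkoxide and the C3 methoxy group while the bulky silyl ether shields C5; silylation and hydrolytic work-up return the aldehyde.

**Step 3**
Reactants: 2 3-methoxy-4-[(triisopropylsilyl)oxy]benzaldehyde; 7 4-vinyl-1,3-dioxolan-2-one (vinyl ethylene carbonate, racemic)
Product: 8 (1S,2R)-1-{3-methoxy-4-[(triisopropylsilyl)oxy]phenyl}-2-vinylpropane-1,3-diol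
Conditions: [Ir(cod)Cl]2 (cat.), (S)-SEGPHOS (cat.), 4-cyano-3-nitrobenzoic acid (cat.), K3PO4 (cat.), i-PrOH, THF, 60 °C
Reagents that add atoms: none
Why: Iridium-catalysed transfer-hydrogenative carbonyl (hydroxymethyl)allylation, in which the carbonate ionises with loss of CO2 to a hydroxymethyl-substituted allyl–iridium species (isopropanol as terminal reductant) that should add to the aldehyde through a closed chair transition state to give the anti diol, the chiral bisphosphine setting the absolute configuration at C2.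

**Step 4**
Reactants: 8 (1S,2R)-1-{3-methoxy-4-[(triisopropylsilyl)oxy]phenyl}-2-vinylpropane-1,3-diol
Product: 9 (1S,2R)-1-{3-methoxy-4-[(triisopropylsilyl)oxy]phenyl}-2-vinylpropane-1,3-diyl diacetate
Conditions: Ac2O, pyridine, DMAP (cat.), CH2Cl2, 0 °C → rt
Reagents that add atoms: acetic anhydride, CC(=O)OC(C)=O
Why: Exhaustive acylation needs no selectivity, since the primary acetate is the one found in the target and the benzylic acetate becomes the leaving group of step 8.

**Step 5**
Reactants: 9 (1S,2R)-1-{3-methoxy-4-[(triisopropylsilyl)oxy]phenyl}-2-vinylpropane-1,3-diyl diacetate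
Product: 11 (1S,2R)-2-(2-hydroxyethyl)-1-{3-methoxy-4-[(triisopropylsilyl)oxy]phenyl}propane-1,3-diyl diacetate, via B-alkyl-9-borabicyclononane 10 (not isolated)
Conditions: 9-BBN, THF, 0 °C → rt; then 30% H2O2, aq. NaOAc, 0 °C → rt
Reagents that add atoms: hydrogen peroxide, OO; 9-borabicyclo[3.3.1]nonane, B1C2CCCC1CCC2 (boron and ring kept only in 10)
Why: Anti-Markovnikov hydroboration–oxidation of the terminal alkene; 9-BBN tolerates esters and the acetate-buffered peroxide oxidation avoids the hydroxide that would cleave the acetates.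

**Step 6**
Reactants: 11 (1S,2R)-2-(2-hydroxyethyl)-1-{3-methoxy-4-[(triisopropylsilyl)oxy]phenyl}propane-1,3-diyl diacetate
Product: 12 (1S,2R)-1-{3-methoxy-4-[(triisopropylsilyl)oxy]phenyl}-2-(2-oxoethyl)propane-1,3-diyl diacetate
Conditions: Dess–Martin periodinane, CH2Cl2, 0 °C → rt
Reagents that add atoms: none
Why: Dess–Martin oxidation of the primary alcohol is mild and non-basic, should leave both acetates and the silyl ether untouched, and cannot epimerise C2, which is beta to the new carbonyl group.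

**Step 7**
Reactants: 12 (1S,2R)-1-{3-methoxy-4-[(triisopropylsilyl)oxy]phenyl}-2-(2-oxoethyl)propane-1,3-diyl diacetate; 6 3-methoxy-4-[(triisopropylsilyl)oxy]-2-(trimethylsilyl)benzaldehyde
Product: 13 (1S,2R)-2-{(E)-1-formyl-2-[3-methoxy-4-[(triisopropylsilyl)oxy]-2-(trimethylsilyl)phenyl]vinyl}-1-{3-methoxy-4-[(triisopropylsilyl)oxy]phenyl}propane-1,3-diyl diacetate
Conditions: pyrrolidine (30 mol%), propionic acid (30 mol%), 4 Å molecular sieves, CH2Cl2, rt → 40 °C
Reagents that add atoms: none
Why: Amine-catalysed crossed aldol condensation between the only enolisable aldehyde and the non-enolisable aryl aldehyde should give the thermodynamically preferred E-enal, with ring A cis to C2 as the cyclisation requires, while C2 (not alpha to the carbonyl group) keeps its configuration.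

**Step 8**
Reactants: 13 (1S,2R)-2-{(E)-1-formyl-2-[3-methoxy-4-[(triisopropylsilyl)oxy]-2-(trimethylsilyl)phenyl]vinyl}-1-{3-methoxy-4-[(triisopropylsilyl)oxy]phenyl}propane-1,3-diyl diacetate
Product: 15 [(1S,2R)-3-formyl-8-methoxy-1-{3-methoxy-4-[(triisopropylsilyl)oxy]phenyl}-7-[(triisopropylsilyl)oxy]-1,2-dihydronaphthalen-2-yl]methyl acetate, via benzylic cation 14 (not isolated)
Conditions: Me3SiOTf (20 mol%), 2,6-di-tert-butyl-4-methylpyridine (30 mol%), CH2Cl2, −78 → −30 °C
Reagents that add atoms: none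
Why: Proposed new method: catalytic Me3SiOTf should silylate and ionise the benzylic acetate of 13 to the para-siloxybenzyl cation 14, in which C1 is planar so that both C1 epimers converge; the cation, held next to ring A by the E-configured C3=C4 bond, attacks the silicon-bearing C8a, and the beta-silyl arenium ion then passes Me3Si+ to triflate, which regenerates the catalyst and releases no proton. The closest known reactions are the silicon-directed ipso Pictet–Spengler cyclisation, which likewise forces closure between a side chain and a methoxy group, and the acid-mediated Friedel–Crafts closure of dibenzylidenesuccinates and alpha-hydroxybenzyl lignan precursors to trans-1-aryl-1,2-dihydronaphthalenes. Ring B is the only ring closed, in a 6-endo mode with respect to the C4a–C8a arene bond (ipso electrophilic aromatic substitution at C8a). The new stereocentre C1 is controlled by the existing C2 centre: in the half-chair transition state CH2OAc on C2 sits pseudoaxial (allylic strain with the C3 formyl group) and ring C takes the opposite face, pseudoaxial and away from the C8 methoxy group, which should give the 1,2-trans (1S,2R) product. The step needs regioselectivity for C8a over C5, secured by the ipso-directing SiMe3 group together with the ortho C8 methoxy group, and retention at C2, secured by the absence of Brønsted acid (hindered pyridine buffer) so that any styrene formed by proton loss cannot be reprotonated.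

**Step 9**
Reactants: 15 [(1S,2R)-3-formyl-8-methoxy-1-{3-methoxy-4-[(triisopropylsilyl)oxy]phenyl}-7-[(triisopropylsilyl)oxy]-1,2-dihydronaphthalen-2-yl]methyl acetate
Product: 16 [(1S,2R)-3-formyl-7-hydroxy-1-(4-hydroxy-3-methoxyphenyl)-8-methoxy-1,2-dihydronaphthalen-2-yl]methyl acetate (target)
Conditions: Bu4NF, AcOH, THF, 0 °C
Reagents that add atoms: none
Why: Fluoride-mediated cleavage of both aryl silyl ethers, buffered with acetic acid so that the phenoxides cannot attack the primary acetate or the enal; no stereocentre is touched.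

**Compound list**

1 | vanillin (4-hydroxy-3-methoxybenzaldehyde) | O=Cc1ccc(O)c(OC)c1 | starting material
2 | 3-methoxy-4-[(triisopropylsilyl)oxy]benzaldehyde | O=Cc1ccc(O[Si](C(C)C)(C(C)C)C(C)C)c(OC)c1 | intermediate
3 | lithium alpha-amino alkoxide of 2 (adduct with lithium N,N,N'-trimethylethylenediamide) | [Li]OC(N(C)CCN(C)C)c1ccc(O[Si](C(C)C)(C(C)C)C(C)C)c(OC)c1 | intermediate (not isolated)
4 | 2-lithio alpha-amino alkoxide | [Li]OC(N(C)CCN(C)C)c1ccc(O[Si](C(C)C)(C(C)C)C(C)C)c(OC)c1[Li] | intermediate (not isolated)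
5 | 2-(trimethylsilyl) alpha-amino alkoxide | [Li]OC(N(C)CCN(C)C)c1ccc(O[Si](C(C)C)(C(C)C)C(C)C)c(OC)c1[Si](C)(C)C | intermediate (not isolated)
6 | 3-methoxy-4-[(triisopropylsilyl)oxy]-2-(trimethylsilyl)benzaldehyde | O=Cc1ccc(O[Si](C(C)C)(C(C)C)C(C)C)c(OC)c1[Si](C)(C)C | intermediate
7 | 4-vinyl-1,3-dioxolan-2-one (racemic) | C=CC1COC(=O)O1 | starting material
8 | (1S,2R)-1-{3-methoxy-4-[(triisopropylsilyl)oxy]phenyl}-2-vinylpropane-1,3-diol | C=C[C@H](CO)[C@H](O)c1ccc(O[Si](C(C)C)(C(C)C)C(C)C)c(OC)c1 | intermediate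
9 | (1S,2R)-1-{3-methoxy-4-[(triisopropylsilyl)oxy]phenyl}-2-vinylpropane-1,3-diyl diacetate | C=C[C@H](COC(C)=O)[C@H](OC(C)=O)c1ccc(O[Si](C(C)C)(C(C)C)C(C)C)c(OC)c1 | intermediate
10 | B-alkyl-9-borabicyclo[3.3.1]nonane from 9 | C1CCC2CCCC1B2CC[C@H](COC(C)=O)[C@H](OC(C)=O)c1ccc(O[Si](C(C)C)(C(C)C)C(C)C)c(OC)c1 | intermediate (not isolated)
11 | (1S,2R)-2-(2-hydroxyethyl)-1-{3-methoxy-4-[(triisopropylsilyl)oxy]phenyl}propane-1,3-diyl diacetate | OCC[C@H](COC(C)=O)[C@H](OC(C)=O)c1ccc(O[Si](C(C)C)(C(C)C)C(C)C)c(OC)c1 | intermediate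
12 | (1S,2R)-1-{3-methoxy-4-[(triisopropylsilyl)oxy]phenyl}-2-(2-oxoethyl)propane-1,3-diyl diacetate | O=CC[C@H](COC(C)=O)[C@H](OC(C)=O)c1ccc(O[Si](C(C)C)(C(C)C)C(C)C)c(OC)c1 | intermediate
13 | (1S,2R)-2-{(E)-1-formyl-2-[3-methoxy-4-[(triisopropylsilyl)oxy]-2-(trimethylsilyl)phenyl]vinyl}-1-{3-methoxy-4-[(triisopropylsilyl)oxy]phenyl}propane-1,3-diyl diacetate | O=C/C(=C/c1ccc(O[Si](C(C)C)(C(C)C)C(C)C)c(OC)c1[Si](C)(C)C)[C@H](COC(C)=O)[C@H](OC(C)=O)c1ccc(O[Si](C(C)C)(C(C)C)C(C)C)c(OC)c1 | intermediate
14 | benzylic cation at C1 (triflate ion pair; cation shown) | O=C/C(=C/c1ccc(O[Si](C(C)C)(C(C)C)C(C)C)c(OC)c1[Si](C)(C)C)[C@H](COC(C)=O)[CH+]c1ccc(O[Si](C(C)C)(C(C)C)C(C)C)c(OC)c1 | intermediate (not isolated)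
15 | [(1S,2R)-3-formyl-8-methoxy-1-{3-methoxy-4-[(triisopropylsilyl)oxy]phenyl}-7-[(triisopropylsilyl)oxy]-1,2-dihydronaphthalen-2-yl]methyl acetate | COc1cc([C@H]2c3c(ccc(O[Si](C(C)C)(C(C)C)C(C)C)c3OC)C=C(C=O)[C@@H]2COC(C)=O)ccc1O[Si](C(C)C)(C(C)C)C(C)C | intermediate
16 | [(1S,2R)-3-formyl-7-hydroxy-1-(4-hydroxy-3-methoxyphenyl)-8-methoxy-1,2-dihydronaphthalen-2-yl]methyl acetate | COc1cc([C@H]2c3c(ccc(O)c3OC)C=C(C=O)[C@@H]2COC(C)=O)ccc1O | target

**Step count and risks**

Total step count: 9. Longest linear sequence: 8 steps (steps 1, 3, 4, 5, 6, 7, 8, 9).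

Steps most likely to fail:

1. Step 8 (proposed new method). The cation may lose the C2 proton (E1) faster than it closes the ring, or it may attack C5 after loss of silicon, giving the wrong regiochemistry. The fallback sets out from aldehyde 12 and returns at 15.
   - Commercial 6-bromovanillin (2-bromo-4-hydroxy-5-methoxybenzaldehyde) is silylated (i-Pr3SiCl, imidazole) to 2-bromo-5-methoxy-4-[(triisopropylsilyl)oxy]benzaldehyde F1.
   - Amine-catalysed condensation with 12, as in step 7, should give the bromo enal (1S,2R)-2-{(E)-2-[2-bromo-5-methoxy-4-[(triisopropylsilyl)oxy]phenyl]-1-formylvinyl}-1-{3-methoxy-4-[(triisopropylsilyl)oxy]phenyl}propane-1,3-diyl diacetate F2.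
   - Classical Friedel–Crafts closure of the benzylic acetate (BF3·OEt2, CH2Cl2, −40 °C) can then only occur at the free ortho position C8a, because C5 is blocked by bromine (the halogen-blocking tactic of isoquinoline synthesis). It should give [(1S,2R)-5-bromo-3-formyl-8-methoxy-1-{3-methoxy-4-[(triisopropylsilyl)oxy]phenyl}-7-[(triisopropylsilyl)oxy]-1,2-dihydronaphthalen-2-yl]methyl acetate F3.
   - Radical hydrodebromination (Bu3SnH, AIBN, toluene, 80 °C) leads back to 15.

2. Step 7. The hindered, electron-rich aldehyde 6 may react too slowly, so that self-condensation of 12 takes over. The fallback sets out from 12 and 6 and returns at 13, replacing the aldol by olefin metathesis.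
   - Organocatalytic alpha-methylenation of 12 (aqueous formaldehyde, pyrrolidine, propionic acid) should give (1S,2R)-1-{3-methoxy-4-[(triisopropylsilyl)oxy]phenyl}-2-(3-oxoprop-1-en-2-yl)propane-1,3-diyl diacetate F4.
   - Wittig methylenation of 6 (Ph3P=CH2, THF, 0 °C) should give 2-methoxy-1-[(triisopropylsilyl)oxy]-3-(trimethylsilyl)-4-vinylbenzene F5.
   - Cross-metathesis of F4 with F5 (second-generation Hoveyda–Grubbs catalyst, RuCl2(H2IMes)(=CH-C6H4-2-O-i-Pr), CH2Cl2, 40 °C) should give the E-enal 13 with loss of ethylene.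

3. Step 3. Enantio- or diastereocontrol may be insufficient with the electron-rich silyloxy aldehyde, or the sense of induction may be the wrong one. The fallback sets out from 2 and returns at 12, so that steps 4 to 6 are bypassed as well.
   - (S)-4-Benzyl-3-(pent-4-enoyl)-1,3-oxazolidin-2-one F6 is made from (S)-4-benzyl-1,3-oxazolidin-2-one, n-BuLi and pent-4-enoyl chloride.
   - Boron-mediated Evans syn-aldol addition to 2 (Bu2BOTf, i-Pr2NEt, CH2Cl2, −78 °C) should give (S)-4-benzyl-3-[(2S,3S)-3-hydroxy-3-{3-methoxy-4-[(triisopropylsilyl)oxy]phenyl}-2-(prop-2-en-1-yl)propanoyl]-1,3-oxazolidin-2-one F7, with the auxiliary fixing C2.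
   - LiBH4 (THF, MeOH, 0 °C) removes the auxiliary to give (1S,2R)-2-allyl-1-{3-methoxy-4-[(triisopropylsilyl)oxy]phenyl}propane-1,3-diol F8.
   - Ac2O and pyridine give (1S,2R)-2-allyl-1-{3-methoxy-4-[(triisopropylsilyl)oxy]phenyl}propane-1,3-diyl diacetate F9.
   - Oxidative cleavage of the allyl group (OsO4 cat., NaIO4, 2,6-lutidine, dioxane–water) gives aldehyde 12.

**Further compounds**

F1 | step 8 | 2-bromo-5-methoxy-4-[(triisopropylsilyl)oxy]benzaldehyde | O=Cc1cc(OC)c(O[Si](C(C)C)(C(C)C)C(C)C)cc1Br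
F2 | step 8 | (1S,2R)-2-{(E)-2-[2-bromo-5-methoxy-4-[(triisopropylsilyl)oxy]phenyl]-1-formylvinyl}-1-{3-methoxy-4-[(triisopropylsilyl)oxy]phenyl}propane-1,3-diyl diacetate | O=C/C(=C/c1cc(OC)c(O[Si](C(C)C)(C(C)C)C(C)C)cc1Br)[C@H](COC(C)=O)[C@H](OC(C)=O)c1ccc(O[Si](C(C)C)(C(C)C)C(C)C)c(OC)c1
F3 | step 8 | [(1S,2R)-5-bromo-3-formyl-8-methoxy-1-{3-methoxy-4-[(triisopropylsilyl)oxy]phenyl}-7-[(triisopropylsilyl)oxy]-1,2-dihydronaphthalen-2-yl]methyl acetate | COc1cc([C@H]2c3c(c(Br)cc(O[Si](C(C)C)(C(C)C)C(C)C)c3OC)C=C(C=O)[C@@H]2COC(C)=O)ccc1O[Si](C(C)C)(C(C)C)C(C)C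
F4 | step 7 | (1S,2R)-1-{3-methoxy-4-[(triisopropylsilyl)oxy]phenyl}-2-(3-oxoprop-1-en-2-yl)propane-1,3-diyl diacetate | C=C(C=O)[C@H](COC(C)=O)[C@H](OC(C)=O)c1ccc(O[Si](C(C)C)(C(C)C)C(C)C)c(OC)c1
F5 | step 7 | 2-methoxy-1-[(triisopropylsilyl)oxy]-3-(trimethylsilyl)-4-vinylbenzene | C=Cc1ccc(O[Si](C(C)C)(C(C)C)C(C)C)c(OC)c1[Si](C)(C)C
F6 | step 3 | (S)-4-benzyl-3-(pent-4-enoyl)-1,3-oxazolidin-2-one | C=CCCC(=O)N1[C@@H](Cc2ccccc2)COC1=O
F7 | step 3 | (S)-4-benzyl-3-[(2S,3S)-3-hydroxy-3-{3-methoxy-4-[(triisopropylsilyl)oxy]phenyl}-2-(prop-2-en-1-yl)propanoyl]-1,3-oxazolidin-2-one | C=CC[C@H](C(=O)N1[C@@H](Cc2ccccc2)COC1=O)[C@H](O)c1ccc(O[Si](C(C)C)(C(C)C)C(C)C)c(OC)c1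
F8 | step 3 | (1S,2R)-2-allyl-1-{3-methoxy-4-[(triisopropylsilyl)oxy]phenyl}propane-1,3-diol | C=CC[C@H](CO)[C@H](O)c1ccc(O[Si](C(C)C)(C(C)C)C(C)C)c(OC)c1
F9 | step 3 | (1S,2R)-2-allyl-1-{3-methoxy-4-[(triisopropylsilyl)oxy]phenyl}propane-1,3-diyl diacetate | C=CC[C@H](COC(C)=O)[C@H](OC(C)=O)c1ccc(O[Si](C(C)C)(C(C)C)C(C)C)c(OC)c1
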